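A flask charged with equal amounts of two mirror-image substrates, which uses up both, cannot end with an excess of one product unless the wrong substrate keeps turning into the right one while the coupling runs. So we compare the speed of that turning with the speed of the coupling.

| setting | beta | theta | north | south-west | east | west |
|---|---|---|---|---|---|---|
| left-handed substrate | 16 mM | 16 mM | 16 mM | 16 mM | 16 mM | 16 mM |
| right-handed substrate | 16 mM | 16 mM | 16 mM | 16 mM | 16 mM | 16 mM |
| coupling partner | 18 mM | 26 mM | 35.2 mM | 35.2 mM | 35.2 mM | 35.2 mM |
| free catalyst | 83 µM | 83 µM | 83 µM | 83 µM | 83 µM | 83 µM |
| racemization catalyst | 9.8 µM | 9.8 µM | 9.8 µM | 9.8 µM | 9.8 µM | 9.8 µM |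
| temperature | 75 °C | 100 °C |  | 120 °C | 100 °C | 80 °C |
| remark | run made earlier | run made earlier | at 80 °C until 4.0 min, from then on at 120 °C |  |  |  |
| time |  |  | 8.0 min | 8.0 min | 8.0 min | 8.0 min |

| run | time / min | left-handed product / % | right-handed product / % | left-handed substrate / % |
|---|---|---|---|---|
| beta | 8.00 | 31.6 | 8.6 | 22.1 |
| beta | 15.0 | 38.7 | 11.3 | 21.6 |
| beta | 25.0 | 39.2 | 13.5 | 23.9 |
| beta | 30.0 | 41.5 | 12.8 | 23.2 |
| beta | 40.0 | 41.8 | 13.6 | 20.3 |
| beta | 50.0 | 40.3 | 12.4 | 22.1 |
| theta | 2.50 | 32.2 | 12.6 | 21.7 |
| theta | 4.00 | 37.5 | 15.2 | 20.3 |
| theta | 6.00 | 40.3 | 16.6 | 20.4 |
| theta | 8.00 | 44.1 | 17.4 | 19.1 |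
| theta | 10.0 | 45.2 | 19.0 | 17.0 |
| theta | 15.0 | 51.0 | 19.0 | 13.5 |

(each reading ± 1 percentage point)

* the best flask by excess of left-handed product over right-handed product; "all alike" if 1.5 percentage points covers them all (north / south-west / east / west / all alike)
* excess of left-handed product over right-handed product at the end, north
* excess of left-handed product over right-handed product at the end, south-west
* excess of left-handed product over right-handed product at the end, east
* excess of left-handed product over right-handed product at the end, west

- free catalyst is single-handed; left-handed substrate and right-handed substrate are mirror images of each other, charged as a racemate, each of them at the stated concentration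
- reactions considered so far: coupling partner + free catalyst + left-handed substrate -> free catalyst + left-handed product; coupling partner + free catalyst + right-handed substrate -> free catalyst + right-handed product; left-handed substrate + racemization catalyst <-> right-handed substrate + racemization catalyst; free catalyst <-> dormant form
- an excess is the difference of the two amounts in percent of their sum
- an excess is below zero if the other one leads

The bench rule is this: if racemization keeps the two substrates equal, the single-handed free catalyst makes left-handed and right-handed product in a fixed ratio s, the selectivity factor, and the excess is s less one over s plus one. We find its border by counting half-lives. Let t_r be the half-life of the gap between right-handed and left-handed substrate, the right-handed amount coming from the balance of percentages. In theta the gap reads 12 percentage points, then 2.3 points, so t_r reads 1.48 min, with much scatter in so small a gap. Let t_c be the early half-life of the substrates, treated as pseudo-first-order in them, from the first theta products and scaled by the partner charge to the recipe: 2.15 min. The count N, the racemization half-lives passing in one coupling half-life, is 1.45 for east. At so low a count the substrates need not stay equal, as theta's first gap of 12 points shows, so we take the rule as a ceiling.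

The same reckoning on beta, at 75 °C, gives 0.944, a lower count than east's. Beta's first product ratio, left-handed over right-handed, reads 3.67 against 2.56 in theta. So the colder run shows the lower count and the higher ratio, and we expect the flasks closer together than the forecast has them.

The forecast names west, at 50% (45% to 56%), with north 45%, east 41% and south-west 33%: “South-west loses selectivity”.

The flasks give all alike: north 40.1%, south-west 39.3%, east 40.1%, west 40.0%.

    coupling partner + free catalyst + left-handed substrate → free catalyst + left-handed product (k = 5700 M⁻² s⁻¹, Ea = 31.0 kJ mol⁻¹)
    coupling partner + free catalyst + right-handed substrate → free catalyst + right-handed product (k = 1900 M⁻² s⁻¹, Ea = 39.0 kJ mol⁻¹)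
    left-handed substrate + racemization catalyst ⇌ right-handed substrate + racemization catalyst, rate k3*[racemization catalyst]*[left-handed substrate] forward; the back reaction follows from the equilibrium constant (k = 540 M⁻¹ s⁻¹, Ea = 56.0 kJ mol⁻¹)
    free catalyst ⇌ dormant form (K = 1.90, k = 0.00480 s⁻¹, Ea = 118 kJ mol⁻¹, ΔH = −17.0 kJ mol⁻¹)
    (constants at 100 °C)

East, with its count of 1.45, ended at 40.1%. South-west starts with a rate ratio of 2.6, so the bench rule gives it 44.9%, and it stands lower, at 39.3%. Its neighbour holds more partner, 60 mM against 35.2 mM, at the same temperature, so by our scaling its count is south-west's times 0.587. The neighbour's excess is 34.2%, below south-west's, with right-handed product at 32.1%.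

(All runs were generated by integration with constants of no real substance; scatter was added.)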